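Time comes first. Substrate opens to the open intermediate and partner turns into the second intermediate. The open intermediate then either meets the second intermediate, giving target, or pairs with itself, giving homo product.

all flasks: substrate 0.30 M

| charge | partner | remark | time |
|---|---|---|---|
| Friday's | 0.75 equiv | run made earlier |  |
| Saturday's | 1.7 equiv | run made earlier |  |
| theta | 1.20 equiv |  | 40 h |
| alpha | 2.40 equiv |  | 40 h |

| run | time / h | target / % |
|---|---|---|
| Friday's | 2.50 | 27.2 |
| Friday's | 5.00 | 28.2 |
| Friday's | 12.0 | 28.8 |
| Friday's | 30.0 | 28.0 |
| Saturday's | 4.00 | 44.8 |
| Saturday's | 10.0 | 44.4 |
| Saturday's | 20.0 | 44.7 |
| Saturday's | 30.0 | 45.6 |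

(readings scatter by 0.5 percentage points)
- which of the two there is more of at the end, counted by the substrate in each, theta (target / homo product)
- which of the two there is more of at the end, counted by the substrate in each, alpha (target / homo product)
- how much target is there at the end, in percent of the substrate charged: theta
- how much target is there at the end, in percent of the substrate charged: alpha
- percent here means substrate units held: one homo product counts as two
- the numbers in the tables scatter by 0.5 percentage points (one standard deviation)
- reactions considered so far: substrate -> open intermediate; open intermediate + second intermediate -> target; 2 open intermediate -> homo product; partner -> second intermediate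

Target is already level at 5.00 h in Friday's run and at 4.00 h in Saturday's, so we read plateaus, 28.3% and 44.9%, and take them to hold at 40 h.

A power law through them has slope 0.562. Target cannot pass 100%, so we expect that slope to fall as partner grows. On that expectation the law gives the lower end of our estimate for theta and the upper end for alpha, and Saturday's plateau gives the other end of each:

theta: 36.9% to 44.9%
alpha: 44.9% to 54.5%

To tighten this, we count what is not target as homo product and work with the odds, target over homo product, an integrated selectivity factor. The rate ratio of the two ends goes as c(second intermediate)/c(open intermediate), so we try a steady power for the rise of the odds with partner. We call it the odds exponent, the logarithmic rise of odds per logarithmic rise of equivalents: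

odds: 0.395 and 0.814, exponent 0.883
theta: odds 0.599, target 37.4%
alpha: odds 1.10, target 52.5%

The forecast says 37.5% and homo product ahead for theta, 53% for alpha, where “target narrowly leads”. Both numbers lie inside our brackets,  and its choices match our odds.

    substrate → open intermediate (k = 0.00100 s⁻¹)
    open intermediate + second intermediate → target (k = 0.00720 L mol⁻¹ s⁻¹)
    2 open intermediate → homo product (k = 0.00400 L mol⁻¹ s⁻¹)
    partner → second intermediate (k = 1.40 × 10⁻⁴ s⁻¹)

Theta holds 37.1% target and alpha 52.8%, each inside its bracket. Target equals homo product at 2.13 equiv of partner, and alpha stands at 2.40 equiv. Theta's odds come to 0.590 against the carried 0.599, and alpha's to 1.12 against 1.10. Carried to the same flask as theta but with 3.00 equiv of partner, the exponent 0.883 gives odds 1.34, or 57.3% target, and that flask holds 58.2%.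

The runs were generated by integration with made-up constants.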